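## Analysis of the target

The target (24) is a longipinane, tricyclo[5.4.0.0^2,8]undecane. A cyclobutane (C1, C2, C8, C7) is spanned on one face by the enone bridge C9(=O)–C10=C11(CH3), running from C8 to C1, and on the other face by the chain C3–C4–C5–C6, running from C2 to C7. This numbering is used throughout: C1 is the allylic cyclobutane CH, C2 the methyl-bearing quaternary carbon, C3 the angeloyloxy carbinol, C4 a CH2, C5 the tigloyloxy carbinol, C6 the C(CH3)2, C7 the cyclobutane CH next to C6, and C8 the cyclobutane CH next to the ketone C9.

There are six stereocentres. C1, C2, C7 and C8 are locked to each other by the cage, so only its absolute sense is free. C3 and C5 are trans to each other: C3–O lies on the C8 flank of the cage and C5–O on the C1 flank.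

The sensitive groups are the (Z)-2-methylbut-2-enoate on O3, which isomerises easily to the (E)-ester, the γ-enolisable and light-sensitive bicyclic enone, and two hindered secondary esters.

Three things make the synthesis hard. The cyclobutane carries a quaternary carbon and sits between a six- and a seven-membered ring. The two faces of the seven-membered ring are related by a local pseudo-mirror plane (through C2, C7 and C10), so the cage gives little bias at C3 and C5. And two similar hindered hydroxyls must take the two geometric isomers of one acyl group.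

The strategy rests on one feature: the C9 ketone and C3 (at the ketone oxidation level) are 1,4-related across the cyclobutane bond C8–C2. That bond therefore joins two carbonyl α-carbons.

## Retrosynthetic reasoning

24 is cut at the O3–acyl bond to alcohol 22 and angelic anhydride 23. The (Z)-ester goes on last because it is the group most easily isomerised, and 22 has only one free hydroxyl.

22 is cut at the O5–acyl bond and at C3–H, both of which come from aldehyde 21 in one redox-neutral step on hydroxy ketone 20. This single operation sets C3 trans to C5 and places the (E)-ester on O5, so the two similar hydroxyls never have to be told apart.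

20 is cut at C5–O back to the cycloheptenone of 18. The oxygen enters by conjugate addition of boron and oxidation. Because the two faces of C5 are nearly mirror-related, a chiral copper catalyst has to choose the face.

18 is cut at C8–C2 (via 17) to the cis-fused bis-enone 16. This is the only cyclobutane bond flanked by two carbonyl α-carbons, so it can be made by oxidising two enolates. The cut removes one ring and two stereocentres, and the cis fusion of 16 leaves only one way to close.

The cycloheptenone in 16 carries hydrogen at C5, not an alkoxy group. The enone still blocks C4 against deprotonation (C6 is quaternary), so only C2 can be enolised. A 5-alkoxy vinylogous ester would have to come from O-alkylation of an unsymmetrical 1,3-dione, which should favour the less hindered oxygen at C3, the wrong isomer. It would also leave two ketone-level carbons to be reduced and differentiated later.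

16 is cut at the C9 carbonyl oxygen to 15, by allylic oxidation of the only unhindered allylic methylene. 15 is cut at C4=C5 to triene 14, by ring-closing metathesis of two vinyl groups. This avoids any regiochemical question in forming the seven-membered ring.

14 is cut at C3–C4 to the N-methoxy-N-methyl amide 13, and 13 to acid 11 (via 12).

11 is cut at C1–C2 to propanoate 8 (via 9 and 10), by an ester enolate Claisen rearrangement. A Claisen shift is used, not an enolate alkylation, because alkylation next to the bulky C7 substituent would go trans. The suprafacial shift transfers the configuration of the C10–O bond to C1 and gives the cis relationship that the key step needs.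

8 comes from alcohol 6 and acid chloride 7, and 6 from enone 5 by a catalyst-controlled carbonyl reduction.

5 is cut at C1=C11 (aldol condensation) to keto aldehyde 4, and 4 at C7–C8 (Michael addition) to aldehyde 2 and enone 3. The amine-catalysed Michael addition sets C7, the stereocentre from which all others follow. 2 comes from commercial ester 1.

## Alternatives that were turned down

Alternative 1: The cut is at C7–C8 and C1–C11. An intramolecular Diels–Alder reaction of the acyclic silyloxydiene–nitroalkene A1 closes the cyclohexene and the seven-membered ring together and gives the cis-fused nitro bicycle A2.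
- For it: two rings and four stereocentres form in one thermal step. C3 and C5 and their trans relationship are set on an open chain before any cage exists. On that point it is stronger than the chosen route, which must set C5 on the tricycle with a catalyst.
- Against it: the tether closes a seven-membered ring, which is entropically costly and gives weak endo/exo and facial control at a neopentyl dienophile carbon. The hardest bond (C1–C2, cyclobutane, quaternary C2) is still open. It would need a ketone to be unmasked at C3, a nitronate-based closure, and removal of the nitro group from a cyclobutane carbon. Three silyl ethers must be told apart, and A1 needs a long linear synthesis.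
- A stereochemical point: suprafacial addition to an (E)-nitroalkene puts the nitro group trans to C6, while A2 has them cis. The acidic nitro centre would have to be epimerised.
- Comparison: the chosen route reaches a comparable cis-fused bicycle (16) in ten steps with two stereocentres and closes the cyclobutane directly between two carbonyl α-carbons, with no auxiliary group to remove.

Alternative 2: The cut is at three C–C bonds (C6–C7, C7–C8, C1–C2), back to farnesyl diphosphate A3. An α-longipinene synthase would turn A3 into α-longipinene A4 in one cationic cascade.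
- For it: nothing matches it for the hydrocarbon skeleton. All rings and all four cage stereocentres form in one step, which is clearly better than the chosen route up to the carbocycle.
- Against it: A4 has none of the three oxygens. C9 could be oxidised allylically. C3 and C5 are unactivated methylenes next to quaternary carbons, and they must be oxidised selectively, trans to each other, and then differentiated. No flask method is predictable for that, and it would need further tailored oxidases. The route also depends on enzyme supply in the right enantiomeric series and on a diphosphate substrate.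
- Comparison: the chosen route is longer to the core, but every oxygen is placed by ordinary functional-group chemistry. The C9 and C3 carbonyls are the groups that make the key bond, and the enone left by metathesis delivers O5.

Alternative 3: The cut is at C7–C8 and C1–C2, with the seven-membered ring left open. The dienoyl chloride A5 is dehydrohalogenated with Et3N to the vinylketene A6. Its ketene adds across the trisubstituted C2=C8 alkene to give the bicyclo[3.1.1]heptenone A7, in which the cyclobutanone carbon is the future C7.
- For it: this cycloaddition type is well established for this bicyclic system, so the key step has better precedent than the chosen one. C2 follows stereospecifically from the alkene geometry, and the precursor is acyclic.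
- Against it: only the allylic silyloxy centre at C3 controls the facial sense of the cage, and that is not dependable. The seven-membered ring must then be closed by adding a hindered isopropyl ketone enolate (C6) to the cyclobutanone. That aldol is reversible and joins a quaternary carbon to a tertiary cyclobutanol carbon. The tertiary hydroxyl must then be removed from C7 with the right configuration. C9 still has to be oxidised, and the β,γ-unsaturated cyclobutanone is prone to acyl shifts.
- Comparison: the chosen route closes the seven-membered ring first by metathesis in an unstrained setting. The key step then has to form only one bond, and the ring fusion fixes its stereochemistry.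

Key step: step 11

Remark: the cycloheptenone of the key-step pair (16, 18) carries hydrogen at C5 in place of an alkoxy group, for the reasons given above; C5–O is introduced in step 12.
Remark: the carbon that becomes C2 is carried as a mixture of epimers from 11 to 16; it is planar in 17.
Remark: 1, 3, 7, 21 and 23 are taken as commercial (23 is also made in one operation from commercial angelic acid).

## Steps

Step 1
Reactants: 1 methyl 3,3-dimethylpent-4-enoate
Product: 2 3,3-dimethylpent-4-enal
Conditions: iBu2AlH (1.05 equiv), CH2Cl2, −78 °C; aq. potassium sodium tartrate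
Reagents that add atoms: none
Why: Partial reduction of an ester: the aluminium hemiacetal is stable at −78 °C and gives the aldehyde only on work-up; no stereocentre is involved.

Step 2
Reactants: 2 3,3-dimethylpent-4-enal; 3 pent-1-en-3-one
Product: 4 (2S)-2-(2-methylbut-3-en-2-yl)-5-oxoheptanal
Conditions: (S)-2-[methoxy(diphenyl)methyl]pyrrolidine (5 mol %), ethyl 3,4-dihydroxybenzoate (20 mol %), neat, 4 °C
Reagents that add atoms: none
Why: Enamine-catalysed Michael addition: the (E)-enamine of 2 adds to 3 on the face not covered by the methoxy(diphenyl)methyl group, which with the (S)-catalyst should give the (S)-aldehyde and so the configuration of the future C7; the catechol co-catalyst activates the enone by hydrogen bonding.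

Step 3
Reactants: 4 (2S)-2-(2-methylbut-3-en-2-yl)-5-oxoheptanal
Product: 5 (4R)-2-methyl-4-(2-methylbut-3-en-2-yl)cyclohex-2-en-1-one
Conditions: LiOH (1 equiv), iPrOH, rt
Reagents that add atoms: none
Why: Intramolecular aldol condensation: only the ethyl-ketone methylene can reach the aldehyde through a six-membered ring, and dehydration gives the conjugated enone; the stereocentre is not touched (its descriptor changes only because the priorities change), and mild hydroxide at room temperature is chosen so that it is not epimerised through the dienolate.

Step 4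
Reactants: 5 (4R)-2-methyl-4-(2-methylbut-3-en-2-yl)cyclohex-2-en-1-one
Product: 6 (1S,4R)-2-methyl-4-(2-methylbut-3-en-2-yl)cyclohex-2-en-1-ol
Conditions: (R)-2-methyl-CBS-oxazaborolidine [(R)-1-methyl-3,3-diphenyl-tetrahydro-1H,3H-pyrrolo[1,2-c][1,3,2]oxazaborole] (20 mol %), catecholborane (1.5 equiv), toluene, −78 °C; aq. NaOH
Reagents that add atoms: none
Why: Corey–Bakshi–Shibata reduction: the oxazaborolidine binds the carbonyl with the α-methyl-substituted alkene arm as the large group and delivers hydride under catalyst control, the (R)-catalyst giving the (1S)-alcohol, that is hydroxyl cis to the C4 substituent and pseudoaxial; catecholborane at −78 °C should not hydroborate the vinyl group.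

Step 5
Reactants: 6 (1S,4R)-2-methyl-4-(2-methylbut-3-en-2-yl)cyclohex-2-en-1-ol; 7 propanoyl chloride
Product: 8 (1S,4R)-2-methyl-4-(2-methylbut-3-en-2-yl)cyclohex-2-en-1-yl propanoate
Conditions: pyridine (2 equiv), DMAP (5 mol %), CH2Cl2, 0 °C → rt
Reagents that add atoms: none
Why: Acylation of a secondary allylic alcohol with an acid chloride under nucleophilic catalysis; the C–O bond is not broken, so the configuration is kept.

Step 6
Reactants: 8 (1S,4R)-2-methyl-4-(2-methylbut-3-en-2-yl)cyclohex-2-en-1-yl propanoate
Product: 11 2-[(1S,6R)-2-methyl-6-(2-methylbut-3-en-2-yl)cyclohex-2-en-1-yl]propanoic acid, via silyl ketene acetal 9 (not isolated), via trimethylsilyl ester 10 (not isolated)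
Conditions: LiNiPr2 (1.2 equiv), THF, −78 °C; Me3SiCl/Et3N (1:1, 1.5 equiv), −78 °C → rt, then 55 °C; 1 M HCl
Reagents that add atoms: none
Why: Ireland–Claisen rearrangement: the ester enolate is trapped as silyl ketene acetal 9, whose [3,3] shift is suprafacial, so the new C–C bond forms at the alkene terminus on the ring face from which the pseudoaxial C–O bond leaves, cis to the neighbouring 2-methylbut-3-en-2-yl group (the future cis relationship of C1 and C7); the side-chain α-carbon (future C2) forms as a mixture of epimers, which is harmless because it is enolised in step 11.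

Step 7
Reactants: 11 2-[(1S,6R)-2-methyl-6-(2-methylbut-3-en-2-yl)cyclohex-2-en-1-yl]propanoic acid
Product: 13 N-methoxy-N-methyl-2-[(1S,6R)-2-methyl-6-(2-methylbut-3-en-2-yl)cyclohex-2-en-1-yl]propanamide, via acyl imidazole 12 (not isolated)
Conditions: 1,1'-carbonyldiimidazole (1.2 equiv), CH2Cl2, rt; then MeNH(OMe)·HCl (1.5 equiv), rt
Reagents that add atoms: N,O-dimethylhydroxylamine hydrochloride, CNOC.Cl
Why: Amide formation through the acyl imidazolide; no ring stereocentre is involved and the epimer mixture at the α-carbon is carried on.

Step 8
Reactants: 13 N-methoxy-N-methyl-2-[(1S,6R)-2-methyl-6-(2-methylbut-3-en-2-yl)cyclohex-2-en-1-yl]propanamide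
Product: 14 4-[(1S,6R)-2-methyl-6-(2-methylbut-3-en-2-yl)cyclohex-2-en-1-yl]pent-1-en-3-one
Conditions: CH2=CHMgBr (1.5 equiv), THF, −78 → 0 °C; poured into cold 1 M HCl
Reagents that add atoms: vinylmagnesium bromide, C=C[Mg]Br
Why: Weinreb ketone synthesis: the magnesium-chelated tetrahedral adduct survives until the acidic quench, so the vinyl group adds once only, and quenching into acid keeps the released amine from adding to the new enone.

Step 9
Reactants: 14 4-[(1S,6R)-2-methyl-6-(2-methylbut-3-en-2-yl)cyclohex-2-en-1-yl]pent-1-en-3-one
Product: 15 (1S,7R)-2,6,6,11-tetramethylbicyclo[5.4.0]undeca-4,10-dien-3-one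
Conditions: second-generation Hoveyda–Grubbs catalyst (5 mol %), toluene (0.005 M), 80 °C
Reagents that add atoms: none
Why: Ring-closing metathesis of the two monosubstituted alkenes, held close by their cis-1,2 arrangement on the cyclohexene, closes the seven-membered ring as a (Z)-enone with loss of ethene; the trisubstituted ring alkene should not take part and high dilution suppresses intermolecular metathesis.

Step 10
Reactants: 15 (1S,7R)-2,6,6,11-tetramethylbicyclo[5.4.0]undeca-4,10-dien-3-one
Product: 16 (1S,7R)-2,6,6,11-tetramethylbicyclo[5.4.0]undeca-4,10-diene-3,9-dione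
Conditions: Rh2(cap)4 (cap = caprolactamate, 1 mol %), tBuOOH (70 % aq., 5 equiv), K2CO3 (0.5 equiv), CH2Cl2, rt
Reagents that add atoms: tert-butyl hydroperoxide, CC(C)(C)OO
Why: Allylic oxidation of a trisubstituted cyclohexene to the enone: hydrogen abstraction by tert-butylperoxyl radicals should be fastest at the unhindered ring methylene C9, and the peroxide formed there collapses to the conjugated ketone; the cycloheptenone has no γ-hydrogen (C6 is quaternary) and is left alone.

Step 11
Reactants: 16 (1S,7R)-2,6,6,11-tetramethylbicyclo[5.4.0]undeca-4,10-diene-3,9-dione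
Product: 18 (1R,2R,7S,8R)-2,6,6,11-tetramethyltricyclo[5.4.0.0^2,8]undeca-4,10-diene-3,9-dione, via dilithium bis-dienolate 17 (not isolated)
Conditions: 16 added slowly to LiNiPr2 (2.3 equiv), THF, −78 °C; then LiClO4 (0.1 M), constant current (2.1 F per mol, low current density), reticulated vitreous carbon anode, Pt cathode, divided cell (AcOH in the cathode chamber), 0.01 M, −78 → −40 °C; aq. NH4Cl
Reagents that add atoms: none
Why: Proposed new method: LiNiPr2 at −78 °C removes the only kinetically accessible α′-protons (C8–H of the cyclohexenone and C2–H of the cycloheptenone; C6 has no hydrogen and the γ-positions react only under equilibrating conditions) to give bis-dienolate 17, and anodic one-electron oxidation of one dienolate gives an α-keto radical that bonds to the carbon of the neighbouring enolate, the resulting ketyl radical anion then losing a second electron to leave the 1,4-diketone. The closest known reaction type is the intramolecular oxidative coupling of two enolates (with Cu(OTf)2, FeCl3, iodine or an anode), which closes cyclobutanes from diester dianions but has not been shown for two ketone dienolates with formation of a quaternary carbon. The four-membered ring closes in the 4-exo-trig mode with respect to the enolate double bond that is attacked, and no other ring is formed. C8 and C2 are controlled by the cis ring fusion alone: C2 sits pseudoaxially on C1, 1,3-related to C8 across C7, so it can reach only one lobe of the C8 π-system, and the enone bridge and the cycloheptenone bridge can only span opposite faces of the new cyclobutane. A single diastereomer is therefore geometrically possible and both C2 epimers of 16 converge on it. The step needs C–C coupling to win over the five-membered aldol additions (C8 onto C3, C2 onto C9) and over intermolecular coupling; adding 16 to excess base, so that both carbonyl groups are enolates before any current flows, removes the aldol acceptors, and 0.01 M concentration with low current density disfavours dimers. The product cannot enolise at the new bond (C8 is a bridgehead of a bicyclo[3.1.1]heptenone, C2 is quaternary), so further oxidation there is excluded.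

Step 12
Reactants: 18 (1R,2R,7S,8R)-2,6,6,11-tetramethyltricyclo[5.4.0.0^2,8]undeca-4,10-diene-3,9-dione
Product: 20 (1R,2R,5R,7S,8R)-5-hydroxy-2,6,6,11-tetramethyltricyclo[5.4.0.0^2,8]undec-10-ene-3,9-dione, via boryl ketone 19 (not isolated)
Conditions: CuCl (5 mol %), NaOtBu (10 mol %), (R)-1-[(Sp)-2-(diphenylphosphino)ferrocenyl]ethyl-dicyclohexylphosphine (6 mol %), B2pin2 (1.1 equiv), MeOH (2 equiv), THF, rt; then NaBO3·4H2O (5 equiv), THF/H2O, 0 °C → rt
Reagents that add atoms: sodium perborate tetrahydrate, [Na+].[O-]OB=O.O.O.O.O
Why: Copper-catalysed conjugate borylation followed by oxidation: the copper–boryl species adds to the β-monosubstituted cycloheptenone and not to the β,β-disubstituted cyclohexenone; the two faces of C5 differ only through remote groups, so the chiral bisphosphine decides and is chosen to place boron on the C1 flank (if the sense of induction on 18 proves opposite, the enantiomeric ligand is used); perborate replaces boron by hydroxyl with retention.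

Step 13
Reactants: 20 (1R,2R,5R,7S,8R)-5-hydroxy-2,6,6,11-tetramethyltricyclo[5.4.0.0^2,8]undec-10-ene-3,9-dione; 21 (E)-2-methylbut-2-enal
Product: 22 (1R,2R,3R,5R,7S,8R)-3-hydroxy-2,6,6,11-tetramethyl-9-oxotricyclo[5.4.0.0^2,8]undec-10-en-5-yl (E)-2-methylbut-2-enoate
Conditions: SmI2 (0.3 equiv, premixed with 21), 21 (6 equiv), THF, −10 °C
Reagents that add atoms: none
Why: Evans–Tishchenko reduction: the C5 hydroxyl and 21 form a hemiacetal bound to trivalent samarium, whose C–H hydride passes to the C3 carbonyl through a six-membered transition state on the face where the C5–O bond stands, so C3–OH ends up trans (anti) to C5–O and the oxidised aldehyde stays on O5 as the (E)-2-methylbut-2-enoate; the C9 enone has no neighbouring hydroxyl and should not be reduced, and the trans-1,3 relationship on the ring keeps the acyl group from migrating.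

Step 14
Reactants: 22 (1R,2R,3R,5R,7S,8R)-3-hydroxy-2,6,6,11-tetramethyl-9-oxotricyclo[5.4.0.0^2,8]undec-10-en-5-yl (E)-2-methylbut-2-enoate; 23 (Z)-2-methylbut-2-enoic anhydride (angelic anhydride)
Product: 24 (1R,2R,3R,5R,7S,8R)-2,6,6,11-tetramethyl-5-{[(2E)-2-methylbut-2-enoyl]oxy}-9-oxotricyclo[5.4.0.0^2,8]undec-10-en-3-yl (2Z)-2-methylbut-2-enoate
Conditions: LiN(SiMe3)2 (1.05 equiv), THF, −78 °C; 23 (1.5 equiv), −78 → 0 °C; aq. NH4Cl
Reagents that add atoms: none
Why: O-Acylation of the lithium alkoxide with the anhydride: no nucleophilic catalyst or carbodiimide is present, which are the agents that isomerise (Z)-2-methylbut-2-enoyl groups to the (E)-isomer, and one equivalent of base at −78 °C deprotonates the hydroxyl before any C–H acid.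

## Compound list

1 | methyl 3,3-dimethylpent-4-enoate | COC(=O)CC(C)(C)C=C | starting material
2 | 3,3-dimethylpent-4-enal | O=CCC(C)(C)C=C | intermediate
3 | pent-1-en-3-one | CCC(=O)C=C | starting material
4 | (2S)-2-(2-methylbut-3-en-2-yl)-5-oxoheptanal | C=CC(C)(C)[C@@H](C=O)CCC(=O)CC | intermediate
5 | (4R)-2-methyl-4-(2-methylbut-3-en-2-yl)cyclohex-2-en-1-one | C=CC(C)(C)[C@H]1C=C(C)C(=O)CC1 | intermediate
6 | (1S,4R)-2-methyl-4-(2-methylbut-3-en-2-yl)cyclohex-2-en-1-ol | C=CC(C)(C)[C@H]1C=C(C)[C@@H](O)CC1 | intermediate
7 | propanoyl chloride | CCC(Cl)=O | starting material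
8 | (1S,4R)-2-methyl-4-(2-methylbut-3-en-2-yl)cyclohex-2-en-1-yl propanoate | C=CC(C)(C)[C@H]1C=C(C)[C@@H](OC(=O)CC)CC1 | intermediate
9 | (E)-trimethylsilyl ketene acetal of 8 (methyl trans to OSiMe3) | C=CC(C)(C)[C@H]1C=C(C)[C@@H](O/C(=C\C)O[Si](C)(C)C)CC1 | intermediate (not isolated)
10 | trimethylsilyl 2-[(1S,6R)-2-methyl-6-(2-methylbut-3-en-2-yl)cyclohex-2-en-1-yl]propanoate (both α-epimers) | C=CC(C)(C)[C@@H]1CCC=C(C)[C@@H]1C(C)C(=O)O[Si](C)(C)C | intermediate (not isolated)
11 | 2-[(1S,6R)-2-methyl-6-(2-methylbut-3-en-2-yl)cyclohex-2-en-1-yl]propanoic acid (both α-epimers) | C=CC(C)(C)[C@@H]1CCC=C(C)[C@@H]1C(C)C(=O)O | intermediate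
12 | 1-{2-[(1S,6R)-2-methyl-6-(2-methylbut-3-en-2-yl)cyclohex-2-en-1-yl]propanoyl}imidazole (both α-epimers) | C=CC(C)(C)[C@@H]1CCC=C(C)[C@@H]1C(C)C(=O)n1ccnc1 | intermediate (not isolated)
13 | N-methoxy-N-methyl-2-[(1S,6R)-2-methyl-6-(2-methylbut-3-en-2-yl)cyclohex-2-en-1-yl]propanamide (both α-epimers) | C=CC(C)(C)[C@@H]1CCC=C(C)[C@@H]1C(C)C(=O)N(C)OC | intermediate
14 | 4-[(1S,6R)-2-methyl-6-(2-methylbut-3-en-2-yl)cyclohex-2-en-1-yl]pent-1-en-3-one (both C4 epimers) | C=CC(C)(C)[C@@H]1CCC=C(C)[C@@H]1C(C)C(=O)C=C | intermediate
15 | (1S,7R)-2,6,6,11-tetramethylbicyclo[5.4.0]undeca-4,10-dien-3-one (cis-fused, both C2 epimers) | O=C1C=CC(C)(C)[C@@H]2CCC=C(C)[C@@H]2C1C | intermediate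
16 | (1S,7R)-2,6,6,11-tetramethylbicyclo[5.4.0]undeca-4,10-diene-3,9-dione (cis-fused, both C2 epimers) | O=C1C=CC(C)(C)[C@@H]2CC(=O)C=C(C)[C@@H]2C1C | intermediate
17 | dilithium 2,6,6,11-tetramethylbicyclo[5.4.0]undeca-2,4,8,10-tetraene-3,9-diolate (ring fusion as in 16) | [Li]OC1=C(C)[C@H]2C(C)=CC(O[Li])=C[C@H]2C(C)(C)C=C1 | intermediate (not isolated)
18 | (1R,2R,7S,8R)-2,6,6,11-tetramethyltricyclo[5.4.0.0^2,8]undeca-4,10-diene-3,9-dione | O=C1C=CC(C)(C)[C@@H]2[C@H]3C(=O)C=C(C)[C@@H]2[C@]31C | intermediate
19 | (1R,2R,5R,7S,8R)-2,6,6,11-tetramethyl-5-(4,4,5,5-tetramethyl-1,3,2-dioxaborolan-2-yl)tricyclo[5.4.0.0^2,8]undec-10-ene-3,9-dione | O=C1C[C@@H](B2OC(C)(C)C(C)(C)O2)C(C)(C)[C@@H]3[C@H]4C(=O)C=C(C)[C@@H]3[C@]41C | intermediate (not isolated)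
20 | (1R,2R,5R,7S,8R)-5-hydroxy-2,6,6,11-tetramethyltricyclo[5.4.0.0^2,8]undec-10-ene-3,9-dione | O=C1C[C@@H](O)C(C)(C)[C@@H]2[C@H]3C(=O)C=C(C)[C@@H]2[C@]31C | intermediate
21 | (E)-2-methylbut-2-enal | C/C=C(\C)C=O | starting material
22 | (1R,2R,3R,5R,7S,8R)-3-hydroxy-2,6,6,11-tetramethyl-9-oxotricyclo[5.4.0.0^2,8]undec-10-en-5-yl (E)-2-methylbut-2-enoate | O[C@@H]1C[C@@H](OC(=O)/C(C)=C/C)C(C)(C)[C@@H]2[C@H]3C(=O)C=C(C)[C@@H]2[C@]31C | intermediate
23 | (Z)-2-methylbut-2-enoic anhydride | C/C=C(/C)C(=O)OC(=O)/C(C)=C\C | starting material
24 | (1R,2R,3R,5R,7S,8R)-2,6,6,11-tetramethyl-5-{[(2E)-2-methylbut-2-enoyl]oxy}-9-oxotricyclo[5.4.0.0^2,8]undec-10-en-3-yl (2Z)-2-methylbut-2-enoate | C/C=C(/C)C(=O)O[C@@H]1C[C@@H](OC(=O)/C(C)=C/C)C(C)(C)[C@@H]2[C@H]3C(=O)C=C(C)[C@@H]2[C@]31C | target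

## Step count and least certain steps

Total step count: 14. Longest linear sequence: 14 steps (1 → 24).

Step 11 (key step, new method). Ring closure may be outrun. 4-exo closure onto a fully substituted enolate carbon is slow, so the first-formed α-keto radical may be reduced back, abstract hydrogen or couple between molecules. Incomplete deprotonation of the hindered C2 methine would divert material into five-membered aldol closure. The fallback replaces the oxidative coupling by a two-electron intramolecular C-alkylation (4-exo-tet), the classical way of closing bicyclo[3.1.1]heptanones. It sets out from 16. Kinetic mono-enolisation of the cyclohexenone (LiNiPr2, 1.0 equiv, Me3SiCl, THF, −78 °C; the C8 methylene reacts before the C2 methine) should give the cyclohexadienyl silyl ether F1. N-Bromosuccinimide in THF at −78 °C should then brominate C8 on the face away from the pseudoaxial C2, giving the bromo diketone F2. KOtBu in tBuOH/THF at 0 °C enolises C2 reversibly, and the enolate displaces bromide from the rear. The fallback comes back to the route at 18.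

Step 12. The catalyst may not control the face well enough, because the two faces of C5 are nearly mirror-related and the intrinsic bias of 18 is unknown, or addition to the neopentyl β-carbon may be slow. The fallback changes to an epoxide route, setting out from 18. Amine-salt-catalysed nucleophilic epoxidation (9-amino-9-deoxy-epi-quinine bis-trifluoroacetate, 50 % H2O2, dioxane, 40 °C) should give the epoxy diketone F3 with oxygen on the C1 flank. Reductive opening at C4 with (PhSe)2/NaBH4/AcOH in EtOH comes back to the route at 20.

Step 13. The hydride transfer may not take place. The hemiacetal between a neopentyl alcohol and a conjugated, α-branched aldehyde may form too slowly, leaving 20 to undergo retro-aldol cleavage or dehydration on the Lewis acid. The fallback uses a small saturated aldehyde and a protecting-group relay, setting out from 20: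
- SmI2 (0.3 equiv) and acetaldehyde (10 equiv) in THF at −10 °C give the hydroxy acetate F4.
- Et3SiOTf/2,6-lutidine gives the silyl ether acetate F5.
- K2CO3/MeOH gives the C5 alcohol F6.
- (E)-2-Methylbut-2-enoic acid, 2,4,6-trichlorobenzoyl chloride, Et3N and DMAP in toluene give the silyl ether ester F7.
- HF·pyridine in THF comes back to the route at 22.

Step 9. Catalyst loading at the neopentyl vinyl group is slow, and the electron-poor vinyl ketone can consume catalyst, so oligomers may form in place of the ring. The fallback makes the second alkene electron-rich first, setting out from 14. NaBH4/CeCl3·7H2O in MeOH at −78 °C gives the dienol F8. Metathesis with the second-generation Grubbs catalyst in CH2Cl2 at 40 °C gives the bicyclic allylic alcohol F9. Dess–Martin periodinane comes back to the route at 15.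

Step 10. Hydrogen abstraction may occur at the tertiary C1–H or at the C11 methyl in place of C9–H2, or oxygen may be transferred to the wrong end of the allyl radical, giving regioisomeric oxidation products. The fallback builds the enone by a polar sequence, setting out from 15. mCPBA in CH2Cl2 at 0 °C gives the 10,11-epoxide F10. PhSeNa (from (PhSe)2/NaBH4, EtOH) opens it at C10 to the hydroxy selenide F11. H2O2 then eliminates the selenoxide towards C9 to give the tertiary allylic alcohol F12. Oxidative transposition with pyridinium chlorochromate in CH2Cl2 comes back to the route at 16.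

Step 4. The catalyst-preferred face may be mismatched with the substrate's preference for a pseudoequatorial hydroxyl. Diastereoselectivity would then be lost, and with it the cis ring fusion. The fallback uses substrate control and then inversion, setting out from 5. NaBH4/CeCl3·7H2O in MeOH at −78 °C should give the trans alcohol F13. Mitsunobu esterification with propanoic acid (PPh3, diisopropyl azodicarboxylate, THF, 0 °C) inverts C1 and comes back to the route at 8.

## Further compounds

F1 | step 11 | (1S,7S)-2,6,6,11-tetramethyl-9-(trimethylsilyloxy)bicyclo[5.4.0]undeca-4,8,10-trien-3-one | O=C1C=CC(C)(C)[C@@H]2C=C(O[Si](C)(C)C)C=C(C)[C@@H]2C1C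
F2 | step 11 | (1R,7R,8R)-8-bromo-2,6,6,11-tetramethylbicyclo[5.4.0]undeca-4,10-diene-3,9-dione (bromine trans to the C1–C2 bond) | O=C1C=CC(C)(C)[C@@H]2[C@@H](Br)C(=O)C=C(C)[C@@H]2C1C
F3 | step 12 | 4,5-epoxy-2,6,6,11-tetramethyltricyclo[5.4.0.0^2,8]undec-10-ene-3,9-dione, cage as in 18, epoxide oxygen on the C1 flank | O=C1[C@H]2O[C@H]2C(C)(C)[C@@H]3[C@H]4C(=O)C=C(C)[C@@H]3[C@]41C
F4 | step 13 | (1R,2R,3R,5R,7S,8R)-3-hydroxy-2,6,6,11-tetramethyl-9-oxotricyclo[5.4.0.0^2,8]undec-10-en-5-yl acetate | O[C@@H]1C[C@@H](OC(C)=O)C(C)(C)[C@@H]2[C@H]3C(=O)C=C(C)[C@@H]2[C@]31C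
F5 | step 13 | (1R,2R,3R,5R,7S,8R)-2,6,6,11-tetramethyl-9-oxo-3-(triethylsilyloxy)tricyclo[5.4.0.0^2,8]undec-10-en-5-yl acetate | CC[Si](CC)(CC)O[C@@H]1C[C@@H](OC(C)=O)C(C)(C)[C@@H]2[C@H]3C(=O)C=C(C)[C@@H]2[C@]31C
F6 | step 13 | (1R,2R,3R,5R,7S,8R)-5-hydroxy-2,6,6,11-tetramethyl-3-(triethylsilyloxy)tricyclo[5.4.0.0^2,8]undec-10-en-9-one | CC[Si](CC)(CC)O[C@@H]1C[C@@H](O)C(C)(C)[C@@H]2[C@H]3C(=O)C=C(C)[C@@H]2[C@]31C
F7 | step 13 | (1R,2R,3R,5R,7S,8R)-2,6,6,11-tetramethyl-9-oxo-3-(triethylsilyloxy)tricyclo[5.4.0.0^2,8]undec-10-en-5-yl (E)-2-methylbut-2-enoate | CC[Si](CC)(CC)O[C@@H]1C[C@@H](OC(=O)/C(C)=C/C)C(C)(C)[C@@H]2[C@H]3C(=O)C=C(C)[C@@H]2[C@]31C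
F8 | step 9 | 4-[(1S,6R)-2-methyl-6-(2-methylbut-3-en-2-yl)cyclohex-2-en-1-yl]pent-1-en-3-ol (mixture at C3 and C4) | C=CC(C)(C)[C@@H]1CCC=C(C)[C@@H]1C(C)C(O)C=C
F9 | step 9 | (1S,7R)-2,6,6,11-tetramethylbicyclo[5.4.0]undeca-4,10-dien-3-ol (mixture at C2 and C3) | OC1C=CC(C)(C)[C@@H]2CCC=C(C)[C@@H]2C1C
F10 | step 10 | (1S,7R)-10,11-epoxy-2,6,6,11-tetramethylbicyclo[5.4.0]undec-4-en-3-one (either epoxide face serves) | O=C1C=CC(C)(C)[C@@H]2CCC3OC3(C)[C@@H]2C1C
F11 | step 10 | (1S,7R)-11-hydroxy-2,6,6,11-tetramethyl-10-(phenylselanyl)bicyclo[5.4.0]undec-4-en-3-one | O=C1C=CC(C)(C)[C@@H]2CCC([Se]c3ccccc3)C(C)(O)[C@@H]2C1C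
F12 | step 10 | (1S,7R)-11-hydroxy-2,6,6,11-tetramethylbicyclo[5.4.0]undeca-4,9-dien-3-one | O=C1C=CC(C)(C)[C@@H]2CC=CC(C)(O)[C@@H]2C1C
F13 | step 4 | (1R,4R)-2-methyl-4-(2-methylbut-3-en-2-yl)cyclohex-2-en-1-ol | C=CC(C)(C)[C@H]1C=C(C)[C@H](O)CC1
A1 | alternative 1 | (1E,8Z,10E)-4,9-bis(tert-butyldimethylsilyloxy)-3,3,7-trimethyl-1-nitro-6-(triethylsilyloxy)dodeca-1,8,10-triene, C4, C6 and C7 configured as in A2 | C/C=C/C(O[Si](C)(C)C(C)(C)C)=C/[C@H](C)[C@H](O[Si](CC)(CC)CC)C[C@@H](O[Si](C)(C)C(C)(C)C)C(C)(C)/C=C/[N+](=O)[O-]
A2 | alternative 1 | cis-fused bicyclo[5.4.0]undecene silyl enol ether with secondary nitro group | C[C@H]1C=C(O[Si](C)(C)C(C)(C)C)[C@H]2[C@H](C)[C@H](O[Si](CC)(CC)CC)C[C@@H](O[Si](C)(C)C(C)(C)C)C(C)(C)[C@H]2[C@H]1[N+](=O)[O-]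
A3 | alternative 2 | (2E,6E)-farnesyl diphosphate | CC(C)=CCC/C(C)=C/CC/C(C)=C/COP(=O)(O)OP(=O)(O)O
A4 | alternative 2 | α-longipinene, enantiomer with the cage configuration of the target | C1CCC(C)(C)[C@@H]2[C@H]3CC=C(C)[C@@H]2[C@]31C
A5 | alternative 3 | (2E,6E)-8-(tert-butyldimethylsilyloxy)-3,7,11-trimethyl-10-oxododeca-2,6-dienoyl chloride, C8 configured as in A7 | CC(C)C(=O)C[C@@H](O[Si](C)(C)C(C)(C)C)/C(C)=C/CC/C(C)=C/C(Cl)=O
A6 | alternative 3 | (3Z,6E)-8-(tert-butyldimethylsilyloxy)-3,7,11-trimethyldodeca-1,3,6-triene-1,10-dione (vinylketene) | CC(C)C(=O)C[C@@H](O[Si](C)(C)C(C)(C)C)/C(C)=C/C/C=C(/C)C=C=O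
A7 | alternative 3 | 7-[1-(tert-butyldimethylsilyloxy)-4-methyl-3-oxopentyl]-2,7-dimethylbicyclo[3.1.1]hept-2-en-6-one | CC(C)C(=O)C[C@@H](O[Si](C)(C)C(C)(C)C)[C@@]1(C)[C@@H]2CC=C(C)[C@H]1C2=O
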